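The runs were generated by integration with made-up constants; scatter was added.

- I had to commit to a reading at 3.0 min, so I began with the end state: taking one coupling partner per substrate, the flask's coupling partner, charged at less than the substrate, is the limiting reagent and caps conversion at 50.0%.

| flask | substrate | coupling partner | base | remark | time |
|---|---|---|---|---|---|
| Sunday's | 0.10 M | 0.070 M | 0.030 M | run made earlier |  |
| Tuesday's | 0.10 M | 0.11 M | 0.030 M | run made earlier |  |
| flask | 0.10 M | 0.0500 M | 0.0300 M |  | 3.0 min |

| run | time / min | substrate / % | product / % |
|---|---|---|---|
| Sunday's | 0.333 | 95.6 | 4.7 |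
| Sunday's | 0.667 | 92.8 | 7.9 |
| Sunday's | 1.00 | 88.7 | 11.4 |
| Sunday's | 1.33 | 85.6 | 14.0 |
| Sunday's | 1.50 | 85.1 | 15.3 |
| Sunday's | 2.00 | 80.7 | 20.0 |
| Sunday's | 2.50 | 77.9 | 22.5 |
| Tuesday's | 0.333 | 93.7 | 6.1 |
| Tuesday's | 0.667 | 88.2 | 11.4 |
| Tuesday's | 1.00 | 83.8 | 16.2 |
| Tuesday's | 1.33 | 78.5 | 21.7 |
| Tuesday's | 1.50 | 76.8 | 23.7 |
| Tuesday's | 2.00 | 70.7 | 28.5 |
| Tuesday's | 2.50 | 66.8 | 34.0 |

(scatter of a reading: 0.5 percentage points)

- the analysis behind the earlier runs scatters by 0.5 percentage points, standard deviation
- the earlier runs do not show how much of coupling partner is bound; that part of a forecast is a guess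

- part of the substrate that has reacted at 3.0 min
- share of the unused coupling partner that is free and not bound as idle adduct, at 3.0 min

- Next I reckoned the speed. With one coupling partner lost per product, the logarithm of substrate's remaining fraction over coupling partner's remaining fraction grows as a constant times the difference of the charges times the time.
- The last product readings gave 1.77 /M/min on Sunday and 1.83 /M/min on Tuesday. I carried their mean, 1.80 /M/min, as the coupling constant: rate per unit of substrate and of coupling partner.
- The bench rule is pseudo-first-order: hold coupling partner at its charge, and the rule puts the flask at 23.7% reacted.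
- The border is the charge ratio of substrate to coupling partner, 2.00: in this flask the rule's own figure means 47.4% of the coupling partner gone, which contradicts its premise of a constant coupling partner.
- My integrated reckoning, using 1.31 as the ratio of remaining fractions, gave 19.1% reacted, less than the rule. The runs offered me no number for the binding.
- The forecast said 19% reacted and 88% free, and of the free share, “That figure is largely a guess”.
- The flask gave 19.3% reacted and 97.7% free, the free share lying 9.7 percentage points above the forecast.

    substrate + coupling partner + released group → product + 2 released group (k = 8.45 /M²/s)
    coupling partner + released group ⇌ idle adduct, settled at all times (K = 345 /M)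
    base + released group ⇌ salt, settled at all times (K = 24000 /M)
    substrate + coupling partner → product + released group (k = 0.0304 /M/s)

- My coupling constant had given 19.1% for this flask. I applied it to a neighbour flask charged with 0.20 M of coupling partner, the other charges and the time held. There the substrate, charged at less than the coupling partner, is the limiting reagent, and the bench rule gives 66.0%. The integrated reckoning gives 0.583 as the ratio and 58.9% reacted. The neighbour flask gave 58.8% reacted, with 79.1% of its unused coupling partner free.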